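**Strategy.** The route rests on one disconnection, the C13–C16 bond of the bicyclo[3.2.1]octane (ent-kaurane numbering). The key step exploits the way ring D is laid out: C13, a tertiary bridgehead two bonds from the C11 carbonyl, is attached to C16, which carries the exocyclic C17 methylene and is linked by the C15 methylene to the fully substituted bridgehead C8. A C16 alkenyl radical therefore adds to the ring C enone, closes ring D, fixes C13 and leaves ketone and methylene in place. The precursor is a cyclohex-2-enone whose C8 carries formyl and 2-bromoallyl groups and whose C9 bears ring A, with both carboxyls as tert-butyl esters.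

Key step: step 18

**Remarks and assumptions**
- Atom labels C1–C20 follow ent-kaurane numbering (ring A = C1–C5, C10; ring C = C8, C9, C11–C14). TBS = tert-butyldimethylsilyl.
- Spectator groups of the radical precursor: C7 is carried as the non-enolisable formyl group, so no redox change is needed after the key step. Both carboxyls are tert-butyl esters: they resist attack by the neighbouring C6 alkoxide early on, and they are cleaved at the end by O-alkyl fission, which avoids attack at the shielded C19 carbonyl.
- C11 is carried as an (S)-silyloxy centre; it is a temporary control element for C9 and C10 and is erased in step 17.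
- Assumption 1: the sense of induction of the valine-derived lithio-enamine depends on the ligand/solvent; the L-auxiliary is drawn, and the D-auxiliary or the ligand-free medium is used if it is needed to obtain the R ketone 5.
- Assumption 2: the CBS antipode is assigned by the usual model (iodoalkenyl flank as the large group); the other antipode is used if the sense is reversed.
- Compounds 6, 15, 19 and 20 are carried as mixtures at a centre or double bond that is erased in the following step.

**Route**

Step 1
Reactants: 1 tert-butyl 2-oxocyclohexane-1-carboxylate; 2 L-valine tert-butyl ester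
Product: 3 tert-butyl 2-{[(2S)-1-tert-butoxy-3-methyl-1-oxobutan-2-yl]amino}cyclohex-1-ene-1-carboxylate
Conditions: TsOH·H2O (cat.), benzene, reflux, Dean–Stark trap
Reagents that add atoms: none
Why: Condensation of a β-keto ester with a primary amine gives the hydrogen-bonded enamino ester (enamine formation) with azeotropic removal of water, and the valine centre is untouched.

Step 2
Reactants: 3 chiral enamino ester
Product: 5 tert-butyl (1R)-1-methyl-2-oxocyclohexane-1-carboxylate, via α-methyl ketimine 4 (not isolated)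
Conditions: LiN(i-Pr)2, toluene, HMPA (1 equiv), −78 °C; MeI, −78 → −20 °C; then 10% aq. citric acid, rt
Reagents that add atoms: iodomethane, CI; water, O
Why: Auxiliary-controlled alkylation of the metallated chiral enamine, in which lithium is chelated between the enamine nitrogen and the valinate carbonyl so that iodomethane enters on one face and sets the quaternary C4 as R, followed by mild hydrolysis of the ketimine that returns the auxiliary.

Step 3
Reactants: 5 tert-butyl (1R)-1-methyl-2-oxocyclohexane-1-carboxylate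
Product: 6 tert-butyl (1R,3RS)-1,3-dimethyl-2-oxocyclohexane-1-carboxylate
Conditions: LiN(i-Pr)2, THF, −78 °C; MeI, −78 → 0 °C
Reagents that add atoms: iodomethane, CI
Why: Kinetic enolate alkylation is regiodefined because C10 is the only enolisable position of the α-quaternary ketone, and the new centre may be a mixture since it becomes sp2 in the next step.

Step 4
Reactants: 6 tert-butyl (1R,3RS)-1,3-dimethyl-2-oxocyclohexane-1-carboxylate
Product: 7 tert-butyl (1R)-1,3-dimethyl-2-(trifluoromethanesulfonyloxy)cyclohex-2-ene-1-carboxylate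
Conditions: KN(SiMe3)2, THF, −78 °C; PhNTf2, −78 → 0 °C
Reagents that add atoms: N-phenylbis(trifluoromethanesulfonimide), O=S(=O)(N(c1ccccc1)S(=O)(=O)C(F)(F)F)C(F)(F)F
Why: Enol triflate formation, in which deprotonation can only occur at the tertiary C10–H and O-sulfonylation of the potassium enolate gives the tetrasubstituted C5=C10 triflate with C4 untouched.

Step 5
Reactants: 7 enol triflate
Product: 8 tert-butyl (1R)-2-(hydroxymethyl)-1,3-dimethylcyclohex-2-ene-1-carboxylate
Conditions: Bu3SnCH2OH, Pd(PPh3)4 (cat.), LiCl, 1,4-dioxane, 100 °C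
Reagents that add atoms: (tributylstannyl)methanol, CCCC[Sn](CCCC)(CCCC)CO
Why: Stille cross-coupling of the enol triflate transfers the hydroxymethyl group (C6) to C5 without moving the alkene, and the bulky tert-butyl ester does not lactonise with the new primary alcohol.

Step 6
Reactants: 9 cyclohexane-1,3-dione
Product: 10 3-iodocyclohex-2-en-1-one
Conditions: PPh3, I2, Et3N, MeCN, rt
Reagents that add atoms: iodine, II
Why: The enol of the 1,3-dione is activated as its oxyphosphonium salt and displaced by iodide in an addition–elimination (vinylogous acyl substitution) to give the β-iodo enone.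

Step 7
Reactants: 10 3-iodocyclohex-2-en-1-one
Product: 11 (1S)-3-iodocyclohex-2-en-1-ol
Conditions: (R)-2-methyl-CBS-oxazaborolidine (0.2 equiv), BH3·SMe2, THF, −20 °C
Reagents that add atoms: none
Why: Corey–Bakshi–Shibata reduction, in which the oxazaborolidine–borane complex binds the ketone with the iodoalkenyl flank as the large group and delivers hydride to one face only, setting the temporary carbinol centre (C11) as S by 1,2-reduction.

Step 8
Reactants: 11 (1S)-3-iodocyclohex-2-en-1-ol
Product: 12 tert-butyl{[(1S)-3-iodocyclohex-2-en-1-yl]oxy}dimethylsilane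
Conditions: TBSCl, imidazole, DMF, rt
Reagents that add atoms: tert-butyldimethylsilyl chloride, CC(C)(C)[Si](C)(C)Cl
Why: Standard silylation of a secondary allylic alcohol, which leaves the carbinol configuration untouched.

Step 9
Reactants: 8 ring A allylic alcohol; 12 silyloxy alkenyl iodide
Product: 13 tert-butyl (1R)-2-({[(3S)-3-(tert-butyldimethylsilyloxy)cyclohex-1-en-1-yl]oxy}methyl)-1,3-dimethylcyclohex-2-ene-1-carboxylate
Conditions: CuI (10 mol%), 3,4,7,8-tetramethyl-1,10-phenanthroline (20 mol%), Cs2CO3, toluene, 80 °C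
Reagents that add atoms: none
Why: Copper-catalysed Ullmann-type C–O coupling of an alkenyl iodide with a primary allylic alcohol gives the allyl vinyl ether (O on C8) without moving either alkene and below the temperature of the sigmatropic shift, so no stereocentre is touched.

Step 10
Reactants: 13 allyl vinyl ether
Product: 14 tert-butyl (1R,3S)-3-[(1R,2S)-2-(tert-butyldimethylsilyloxy)-6-oxocyclohexyl]-1,3-dimethyl-2-methylidenecyclohexane-1-carboxylate
Conditions: o-xylene, 150 °C, sealed tube (base-washed glass)
Reagents that add atoms: none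
Why: Claisen rearrangement through a chair transition state in which the C9–C10 bond forms on the enol ether face anti to the adjacent C11 silyloxy group (setting C9) and the chair array, with the C10 methyl pseudo-axial and C11 pseudo-equatorial, relays this to the quaternary C10, the boat being disfavoured by the clash between C14 and the C4 quaternary centre.

Step 11
Reactants: 14 Claisen ketone
Product: 15 tert-butyl (1R,2S,3R)-3-[(1S,2S)-2-(tert-butyldimethylsilyloxy)-6-hydroxycyclohexyl]-2-(hydroxymethyl)-1,3-dimethylcyclohexane-1-carboxylate (C8 carbinol epimers)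
Conditions: BH3·THF (excess), THF, 0 °C → rt; then NaOH, H2O2, 0 °C
Reagents that add atoms: hydrogen peroxide, OO
Why: Hydroboration–oxidation (with concurrent reduction of the C8 ketone, restored in step 12) in which borane adds anti-Markovnikov to the exocyclic C5=C6 alkene from the face opposite the two axial groups flanking C5 (the C20 methyl and the C19 ester), so that H5 is delivered axially and the C6 hydroxymethyl group ends equatorial (C5 S).

Step 12
Reactants: 15 diol
Product: 17 (1S,2R,6S)-2-(tert-butoxycarbonyl)-2,6-dimethyl-6-[(1R,2S)-2-(tert-butyldimethylsilyloxy)-6-oxocyclohexyl]cyclohexane-1-carboxylic acid, via keto aldehyde 16 (not isolated)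
Conditions: Dess–Martin periodinane, CH2Cl2, rt; then NaClO2, NaH2PO4, 2-methyl-2-butene, t-BuOH/H2O, rt
Reagents that add atoms: sodium chlorite, [Na+].[O-]Cl=O
Why: Dess–Martin oxidation restores the C8 ketone and gives the C6 aldehyde, which the Pinnick oxidation converts into the acid under buffered conditions that leave the silyl ether, the tert-butyl ester and the C5 and C9 centres untouched.

Step 13
Reactants: 17 keto acid
Product: 18 di-tert-butyl (1R,2S,3S)-1,3-dimethyl-3-[(1R,2S)-2-(tert-butyldimethylsilyloxy)-6-oxocyclohexyl]cyclohexane-1,2-dicarboxylate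
Conditions: tert-butyl 2,2,2-trichloroacetimidate, BF3·OEt2 (cat.), CH2Cl2/cyclohexane, rt
Reagents that add atoms: tert-butyl 2,2,2-trichloroacetimidate, CC(C)(C)OC(=N)C(Cl)(Cl)Cl
Why: Acid-catalysed O-tert-butylation by the imidate proceeds through the tert-butyl cation and is therefore insensitive to the shielding of the C6 carboxyl by the two neighbouring quaternary carbons.

Step 14
Reactants: 18 keto diester
Product: 20 di-tert-butyl (1R,2S,3S)-3-[(1R,6S)-2-formyl-6-(tert-butyldimethylsilyloxy)cyclohexyl]-1,3-dimethylcyclohexane-1,2-dicarboxylate (C8 epimers), via methyl enol ether 19 (not isolated)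
Conditions: MeOCH2PPh3Cl, KN(SiMe3)2, THF, 0 °C → rt; then 2 M aq. HCl/THF (1:10), rt
Reagents that add atoms: (methoxymethyl)triphenylphosphonium chloride, COC[P+](c1ccccc1)(c1ccccc1)c1ccccc1.[Cl-]; water, O
Why: Wittig methoxymethylenation of the C8 ketone and hydrolysis of the enol ether is the standard one-carbon homologation to the aldehyde (C7), with C8 left as a mixture because it is alkylated next and the shielded C9–H not enolised.

Step 15
Reactants: 20 aldehyde; 21 2,3-dibromopropene
Product: 22 di-tert-butyl (1R,2S,3S)-3-[(1S,2R,6S)-2-(2-bromoprop-2-en-1-yl)-2-formyl-6-(tert-butyldimethylsilyloxy)cyclohexyl]-1,3-dimethylcyclohexane-1,2-dicarboxylate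
Conditions: t-BuOK, THF, −20 °C; 2,3-dibromopropene, −20 °C → rt
Reagents that add atoms: none
Why: α-Alkylation of the potassium enolate of an α-branched aldehyde with an allylic bromide creates the quaternary C8, the electrophile entering trans to the very large C10-bearing substituent on the neighbouring C9 (the usual outcome for exocyclic enolates of 2-substituted cyclohexanes), which gives C8 R with C15 anti to C10.

Step 16
Reactants: 22 silyl ether
Product: 23 di-tert-butyl (1R,2S,3S)-3-[(1S,2R,6S)-2-(2-bromoprop-2-en-1-yl)-2-formyl-6-hydroxycyclohexyl]-1,3-dimethylcyclohexane-1,2-dicarboxylate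
Conditions: HF·pyridine, THF/pyridine, 0 °C → rt
Reagents that add atoms: none
Why: Fluoride-mediated cleavage of the secondary silyl ether under buffered conditions spares the tert-butyl esters, the aldehyde and the alkenyl bromide.

Step 17
Reactants: 23 hydroxy aldehyde
Product: 25 di-tert-butyl (1R,2S,3S)-3-[(1S,2R)-2-(2-bromoprop-2-en-1-yl)-2-formyl-6-oxocyclohex-4-en-1-yl]-1,3-dimethylcyclohexane-1,2-dicarboxylate, via saturated ketone 24 (not isolated)
Conditions: IBX (4 equiv), DMSO, 75 °C
Reagents that add atoms: none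
Why: 2-Iodoxybenzoic acid oxidises the C11 alcohol to the ketone and then dehydrogenates it to the enone (IBX dehydrogenation), where only C12–C13 can be desaturated because C8 and C10 carry no hydrogen, and the C9–H flanked by two quaternary carbons keeps its configuration.

Step 18
Reactants: 25 bromoallyl enone
Product: 26 di-tert-butyl (1R,2S,3S)-3-[(1R,2S,5S)-1-formyl-6-methylidene-3-oxobicyclo[3.2.1]octan-2-yl]-1,3-dimethylcyclohexane-1,2-dicarboxylate
Conditions: Bu3SnH (1.3 equiv, syringe pump, 6 h), AIBN (0.2 equiv), benzene (0.01 M), 80 °C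
Reagents that add atoms: none
Why: The stannyl radical abstracts bromine from C16 to give a σ-alkenyl radical, which adds to C13, the β-carbon of the C11 enone, and the resulting C12 α-keto radical takes hydrogen from Bu3SnH to carry the chain. The closest known reaction type is the tin hydride mediated alkenyl radical conjugate cyclisation of 2-bromoallyl-substituted cyclohexenones to bicyclo[3.2.1]octanones. The ring closed is the cyclopentane C16–C15–C8–C14–C13 in a 5-exo-trig mode, the 6-endo attack at C12 being disfavoured by geometry and by polarity. The only new stereocentre, C13, is dictated by C8, because the one-carbon C15 tether can reach C13 only on the face of ring C that carries it, so the bridge is necessarily cis. The step needs ring closure to outrun hydrogen transfer to the alkenyl radical and needs chemoselectivity over the formyl group; slow addition of the stannane at high dilution, the geminal substitution at C8 that holds the arm over the electron-poor acceptor carbon, and the four-membered ring that attack on the formyl carbon would require should secure this.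

Step 19
Reactants: 26 bicyclic di-tert-butyl ester
Product: 28 (1R,2S,3S)-3-[(1R,2S,5S)-1-formyl-6-methylidene-3-oxobicyclo[3.2.1]octan-2-yl]-1,3-dimethylcyclohexane-1,2-dicarboxylic acid, via bis(trimethylsilyl) ester 27 (not isolated)
Conditions: TMSOTf, 2,6-lutidine, CH2Cl2, 0 °C → rt; then pH 4 aq. buffer
Reagents that add atoms: none
Why: Silyl triflate mediated cleavage of tert-butyl esters occurs by O-alkyl fission with loss of isobutene and so needs no attack at the shielded C19 carbonyl, the lutidine-buffered non-protic medium spares the exocyclic methylene, the aldehyde and C9, and the silyl esters hydrolyse on aqueous work-up.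

**Compound list**

1 | tert-butyl 2-oxocyclohexane-1-carboxylate | CC(C)(C)OC(=O)C1CCCCC1=O | starting material
2 | L-valine tert-butyl ester (commercial as the hydrochloride) | CC(C)[C@H](N)C(=O)OC(C)(C)C | starting material
3 | tert-butyl 2-{[(2S)-1-tert-butoxy-3-methyl-1-oxobutan-2-yl]amino}cyclohex-1-ene-1-carboxylate | CC(C)[C@H](NC1=C(C(=O)OC(C)(C)C)CCCC1)C(=O)OC(C)(C)C | intermediate
4 | tert-butyl (1R)-2-{[(2S)-1-tert-butoxy-3-methyl-1-oxobutan-2-yl]imino}-1-methylcyclohexane-1-carboxylate (α-methyl ketimine, not isolated) | C[C@@]1(C(=O)OC(C)(C)C)CCCCC1=N[C@@H](C(C)C)C(=O)OC(C)(C)C | intermediate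
5 | tert-butyl (1R)-1-methyl-2-oxocyclohexane-1-carboxylate | C[C@@]1(C(=O)OC(C)(C)C)CCCCC1=O | intermediate
6 | tert-butyl (1R,3RS)-1,3-dimethyl-2-oxocyclohexane-1-carboxylate | CC1CCC[C@@](C)(C(=O)OC(C)(C)C)C1=O | intermediate
7 | tert-butyl (1R)-1,3-dimethyl-2-(trifluoromethanesulfonyloxy)cyclohex-2-ene-1-carboxylate | CC1=C(OS(=O)(=O)C(F)(F)F)[C@](C)(C(=O)OC(C)(C)C)CCC1 | intermediate
8 | tert-butyl (1R)-2-(hydroxymethyl)-1,3-dimethylcyclohex-2-ene-1-carboxylate | CC1=C(CO)[C@](C)(C(=O)OC(C)(C)C)CCC1 | intermediate
9 | cyclohexane-1,3-dione | O=C1CCCC(=O)C1 | starting material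
10 | 3-iodocyclohex-2-en-1-one | O=C1C=C(I)CCC1 | intermediate
11 | (1S)-3-iodocyclohex-2-en-1-ol | IC1=C[C@@H](O)CCC1 | intermediate
12 | tert-butyl{[(1S)-3-iodocyclohex-2-en-1-yl]oxy}dimethylsilane | IC1=C[C@@H](O[Si](C)(C)C(C)(C)C)CCC1 | intermediate
13 | tert-butyl (1R)-2-({[(3S)-3-(tert-butyldimethylsilyloxy)cyclohex-1-en-1-yl]oxy}methyl)-1,3-dimethylcyclohex-2-ene-1-carboxylate | CC1=C(COC2=C[C@@H](O[Si](C)(C)C(C)(C)C)CCC2)[C@](C)(C(=O)OC(C)(C)C)CCC1 | intermediate
14 | tert-butyl (1R,3S)-3-[(1R,2S)-2-(tert-butyldimethylsilyloxy)-6-oxocyclohexyl]-1,3-dimethyl-2-methylidenecyclohexane-1-carboxylate (4R,9R,10S,11S) | O=C1CCC[C@H](O[Si](C)(C)C(C)(C)C)[C@H]1[C@]2(C)CCC[C@@](C)(C(=O)OC(C)(C)C)C2=C | intermediate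
15 | tert-butyl (1R,2S,3R)-3-[(1S,2S)-2-(tert-butyldimethylsilyloxy)-6-hydroxycyclohexyl]-2-(hydroxymethyl)-1,3-dimethylcyclohexane-1-carboxylate (C8 carbinol epimers) | OC1CCC[C@H](O[Si](C)(C)C(C)(C)C)[C@H]1[C@]2(C)CCC[C@@](C)(C(=O)OC(C)(C)C)[C@H]2CO | intermediate
16 | tert-butyl (1R,2S,3R)-2-formyl-1,3-dimethyl-3-[(1R,2S)-2-(tert-butyldimethylsilyloxy)-6-oxocyclohexyl]cyclohexane-1-carboxylate (keto aldehyde, not isolated) | O=C1CCC[C@H](O[Si](C)(C)C(C)(C)C)[C@H]1[C@]2(C)CCC[C@@](C)(C(=O)OC(C)(C)C)[C@H]2C=O | intermediate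
17 | (1S,2R,6S)-2-(tert-butoxycarbonyl)-2,6-dimethyl-6-[(1R,2S)-2-(tert-butyldimethylsilyloxy)-6-oxocyclohexyl]cyclohexane-1-carboxylic acid | O=C1CCC[C@H](O[Si](C)(C)C(C)(C)C)[C@H]1[C@]2(C)CCC[C@@](C)(C(=O)OC(C)(C)C)[C@H]2C(=O)O | intermediate
18 | di-tert-butyl (1R,2S,3S)-1,3-dimethyl-3-[(1R,2S)-2-(tert-butyldimethylsilyloxy)-6-oxocyclohexyl]cyclohexane-1,2-dicarboxylate | O=C1CCC[C@H](O[Si](C)(C)C(C)(C)C)[C@H]1[C@]2(C)CCC[C@@](C)(C(=O)OC(C)(C)C)[C@H]2C(=O)OC(C)(C)C | intermediate
19 | di-tert-butyl (1R,2S,3S)-3-[(1S,6S)-2-(methoxymethylidene)-6-(tert-butyldimethylsilyloxy)cyclohexyl]-1,3-dimethylcyclohexane-1,2-dicarboxylate (E/Z, not isolated) | COC=C1CCC[C@H](O[Si](C)(C)C(C)(C)C)[C@H]1[C@]2(C)CCC[C@@](C)(C(=O)OC(C)(C)C)[C@H]2C(=O)OC(C)(C)C | intermediate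
20 | di-tert-butyl (1R,2S,3S)-3-[(1R,6S)-2-formyl-6-(tert-butyldimethylsilyloxy)cyclohexyl]-1,3-dimethylcyclohexane-1,2-dicarboxylate (C8 epimers) | O=CC1CCC[C@H](O[Si](C)(C)C(C)(C)C)[C@H]1[C@]2(C)CCC[C@@](C)(C(=O)OC(C)(C)C)[C@H]2C(=O)OC(C)(C)C | intermediate
21 | 2,3-dibromopropene | C=C(Br)CBr | starting material
22 | di-tert-butyl (1R,2S,3S)-3-[(1S,2R,6S)-2-(2-bromoprop-2-en-1-yl)-2-formyl-6-(tert-butyldimethylsilyloxy)cyclohexyl]-1,3-dimethylcyclohexane-1,2-dicarboxylate | C=C(Br)C[C@]1(C=O)CCC[C@H](O[Si](C)(C)C(C)(C)C)[C@H]1[C@]2(C)CCC[C@@](C)(C(=O)OC(C)(C)C)[C@H]2C(=O)OC(C)(C)C | intermediate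
23 | di-tert-butyl (1R,2S,3S)-3-[(1S,2R,6S)-2-(2-bromoprop-2-en-1-yl)-2-formyl-6-hydroxycyclohexyl]-1,3-dimethylcyclohexane-1,2-dicarboxylate | C=C(Br)C[C@]1(C=O)CCC[C@H](O)[C@H]1[C@]2(C)CCC[C@@](C)(C(=O)OC(C)(C)C)[C@H]2C(=O)OC(C)(C)C | intermediate
24 | di-tert-butyl (1R,2S,3S)-3-[(1S,2R)-2-(2-bromoprop-2-en-1-yl)-2-formyl-6-oxocyclohexyl]-1,3-dimethylcyclohexane-1,2-dicarboxylate (not isolated) | C=C(Br)C[C@]1(C=O)CCCC(=O)[C@H]1[C@]2(C)CCC[C@@](C)(C(=O)OC(C)(C)C)[C@H]2C(=O)OC(C)(C)C | intermediate
25 | di-tert-butyl (1R,2S,3S)-3-[(1S,2R)-2-(2-bromoprop-2-en-1-yl)-2-formyl-6-oxocyclohex-4-en-1-yl]-1,3-dimethylcyclohexane-1,2-dicarboxylate (key-step precursor; 4R,5S,8R,9S,10S) | C=C(Br)C[C@]1(C=O)CC=CC(=O)[C@H]1[C@]2(C)CCC[C@@](C)(C(=O)OC(C)(C)C)[C@H]2C(=O)OC(C)(C)C | intermediate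
26 | di-tert-butyl (1R,2S,3S)-3-[(1R,2S,5S)-1-formyl-6-methylidene-3-oxobicyclo[3.2.1]octan-2-yl]-1,3-dimethylcyclohexane-1,2-dicarboxylate (key-step product) | C=C1C[C@]2(C=O)C[C@H]1CC(=O)[C@H]2[C@]1(C)CCC[C@@](C)(C(=O)OC(C)(C)C)[C@H]1C(=O)OC(C)(C)C | intermediate
27 | bis(trimethylsilyl) (1R,2S,3S)-3-[(1R,2S,5S)-1-formyl-6-methylidene-3-oxobicyclo[3.2.1]octan-2-yl]-1,3-dimethylcyclohexane-1,2-dicarboxylate (not isolated) | C=C1C[C@]2(C=O)C[C@H]1CC(=O)[C@H]2[C@]1(C)CCC[C@@](C)(C(=O)O[Si](C)(C)C)[C@H]1C(=O)O[Si](C)(C)C | intermediate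
28 | (1R,2S,3S)-3-[(1R,2S,5S)-1-formyl-6-methylidene-3-oxobicyclo[3.2.1]octan-2-yl]-1,3-dimethylcyclohexane-1,2-dicarboxylic acid (CNP0408869.1; 4R,5S,8R,9S,10S,13S) | C=C1C[C@]2(C=O)C[C@H]1CC(=O)[C@H]2[C@]1(C)CCC[C@@](C)(C(=O)O)[C@H]1C(=O)O | target

**Totals.** Total step count: 19. Longest linear sequence: 16 steps (steps 1–5, then 9–19); the ring C branch (steps 6–8) joins at step 9.

**Three steps most likely to fail**

Step 18 (key step). Hydrogen transfer to the C16 radical before ring closure, or stannyl-radical reduction of the formyl group, would erode the cyclisation. Fallback, from 25 back to 26: the same C13–C16 bond is closed by a reductive Heck cyclisation (Pd(OAc)2, PPh3, HCO2Na, Bu4NCl, DMF, 80 °C). Zerovalent palladium formed in situ inserts into the C16–Br bond, the alkenylpalladium species adds 5-exo to C13, and the C12 palladium enolate is reduced by formate. This fallback forms no compound outside the main list (entry F0).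

Step 15. O-alkylation of the hindered enolate, self-condensation of the aldehyde under base, or entry of the electrophile from the C10 side could lower yield or selectivity. Fallback, from 20 back to 22: the aldehyde is condensed with pyrrolidine (benzene, reflux, Dean–Stark trap) to give the pyrrolidine enamine F3. Heating F3 with 2,3-dibromopropene 21 in MeCN at 80 °C N-allylates it, and a charge-accelerated aza-Claisen shift (or direct C-alkylation) gives the C8-quaternary iminium bromide F4, again on the face away from the C9 substituent. Hydrolysis with aqueous NaOAc/AcOH returns 22.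

Step 9. Slow C–O coupling of the hindered alkoxide, with competing reduction or elimination of the alkenyl iodide, could stall the fragment union. Fallback, from 8 and 10 back to 13: alcohol 8 is deprotonated (NaH, THF, 0 °C) and added to iodoenone 10 in an addition–elimination that gives the vinylogous ester F1. CBS reduction of F1 ((R)-2-methyl-CBS-oxazaborolidine, catecholborane, toluene, −78 °C) gives the acid-sensitive 3-alkoxy allylic alcohol F2 (S at C11), which is silylated at once (TBSCl, imidazole, DMF) to 13.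

Further compounds
F1 | step 9 | tert-butyl (1R)-1,3-dimethyl-2-{[(3-oxocyclohex-1-en-1-yl)oxy]methyl}cyclohex-2-ene-1-carboxylate | CC1=C(COC2=CC(=O)CCC2)[C@](C)(C(=O)OC(C)(C)C)CCC1
F2 | step 9 | tert-butyl (1R)-2-({[(3S)-3-hydroxycyclohex-1-en-1-yl]oxy}methyl)-1,3-dimethylcyclohex-2-ene-1-carboxylate | CC1=C(COC2=C[C@@H](O)CCC2)[C@](C)(C(=O)OC(C)(C)C)CCC1
F3 | step 15 | di-tert-butyl (1R,2S,3S)-1,3-dimethyl-3-[(1S,6S)-2-(pyrrolidin-1-ylmethylidene)-6-(tert-butyldimethylsilyloxy)cyclohexyl]cyclohexane-1,2-dicarboxylate | C(=C1CCC[C@H](O[Si](C)(C)C(C)(C)C)[C@H]1[C@]2(C)CCC[C@@](C)(C(=O)OC(C)(C)C)[C@H]2C(=O)OC(C)(C)C)N3CCCC3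
F4 | step 15 | 1-({(1R,2S,3S)-1-(2-bromoprop-2-en-1-yl)-2-[(1S,2S,3R)-2,3-bis(tert-butoxycarbonyl)-1,3-dimethylcyclohexyl]-3-(tert-butyldimethylsilyloxy)cyclohexyl}methylidene)pyrrolidinium bromide | C=C(Br)C[C@]1(C=[N+]3CCCC3)CCC[C@H](O[Si](C)(C)C(C)(C)C)[C@H]1[C@]2(C)CCC[C@@](C)(C(=O)OC(C)(C)C)[C@H]2C(=O)OC(C)(C)C.[Br-]
F0 | step 18 | none | none
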